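**Strategy.** The route rests on disconnecting the C9–C10 bond of the ten-membered carbocycle (germacrane numbering): the bond between the acetoxy-bearing carbinol C9 and the α-carbon C10 of the C1=C10 enoate. This α-(1-oxyalkyl)acrylate motif is made in one operation by an intramolecular Nozaki–Hiyama–Kishi coupling: a (Z)-α-iodoenoate adds to an α-acyloxy aldehyde, closing the ring, creating C9 and fixing the enoate geometry. The precursor is an open-chain iodo-aldehyde built on the trans-disubstituted α-methylene-γ-butyrolactone, whose C6–C8 stereotriad comes from (R)-glyceraldehyde acetonide by anti-aldol addition and anti-reduction; the 4,5-epoxide is installed last.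

Key step: step 12

Remark: germacrane numbering is used for all intermediates (ring carbons C1–C10, lactone carbons C11–C13, ester carbon C14 on C10, methyl C15 on C4); the three fragment starting materials are taken as commercial.

Step 1
Reactants: 1 tert-butyldimethyl(pent-4-yn-1-yloxy)silane
Product: 3 tert-butyl{[(4E)-5-iodo-4-methylpent-4-en-1-yl]oxy}dimethylsilane, via alkenyldimethylalane 2 (not isolated)
Conditions: AlMe3, Cp2ZrCl2 (cat.), CH2Cl2, 0 °C → rt; then I2, THF, −30 → 0 °C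
Reagents that add atoms: trimethylaluminium C[Al](C)C; iodine II
Why: Negishi zirconium-catalysed carboalumination adds CH3–Al syn across the terminal alkyne with CH3 on the internal carbon, and iodinolysis with retention should give the (E)-alkenyl iodide that carries the future C4=C5 geometry and C15.

Step 2
Reactants: 3 tert-butyl{[(4E)-5-iodo-4-methylpent-4-en-1-yl]oxy}dimethylsilane; 4 methyl 4-chloro-4-oxobutanoate
Product: 7 methyl (5E)-9-{[tert-butyl(dimethyl)silyl]oxy}-6-methyl-4-oxonon-5-enoate, via alkenyllithium 5 (not isolated), via alkenylzinc chloride 6 (not isolated)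
Conditions: tBuLi (2 equiv), Et2O, −78 °C; ZnCl2, THF, −78 → 0 °C; then 4, Pd(PPh3)4 (cat.), THF, 0 °C → rt
Reagents that add atoms: none
Why: Iodine–lithium exchange, transmetalation to zinc and palladium-catalysed Negishi acylation should join the alkenyl unit to the acid chloride with retention of the E geometry, the acid chloride reacting far faster than the methyl ester.

Step 3
Reactants: 7 methyl (5E)-9-{[tert-butyl(dimethyl)silyl]oxy}-6-methyl-4-oxonon-5-enoate; 8 (4R)-2,2-dimethyl-1,3-dioxolane-4-carbaldehyde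
Product: 10 methyl (3R,5E)-9-{[tert-butyl(dimethyl)silyl]oxy}-3-{(S)-[(4R)-2,2-dimethyl-1,3-dioxolan-4-yl](hydroxy)methyl}-6-methyl-4-oxonon-5-enoate, via boron enolate 9 (not isolated)
Conditions: chlorodicyclohexylborane (c-Hex2BCl), Et3N, Et2O, −78 → 0 °C; then 8, −78 → −20 °C; then H2O2, MeOH, pH 7 buffer, 0 °C
Reagents that add atoms: none
Why: The boron chloride/amine pair should give the cross-conjugated (E)-enol borinate at the CH2 next to the ketone, which adds through a chair Zimmerman–Traxler transition state (anti aldol, sets C7 against C8) to the aldehyde face anti to the dioxolane C–O bond (polar Felkin–Anh/Cornforth control, sets C8), so both new stereocentres derive from the (R)-aldehyde.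

Step 4
Reactants: 10 methyl (3R,5E)-9-{[tert-butyl(dimethyl)silyl]oxy}-3-{(S)-[(4R)-2,2-dimethyl-1,3-dioxolan-4-yl](hydroxy)methyl}-6-methyl-4-oxonon-5-enoate
Product: 12 (4R,5R)-5-[(1E)-5-{[tert-butyl(dimethyl)silyl]oxy}-2-methylpent-1-en-1-yl]-4-{(S)-[(4R)-2,2-dimethyl-1,3-dioxolan-4-yl](hydroxy)methyl}oxolan-2-one, via anti-diol ester 11 (not isolated)
Conditions: Me4NBH(OAc)3, MeCN/AcOH (1:1), −30 °C; aqueous NaHCO3 work-up; then pyridinium p-toluenesulfonate (cat.), toluene, 40 °C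
Reagents that add atoms: none
Why: Evans–Saksena reduction delivers hydride intramolecularly from the acetoxyborohydride bound to the C8 hydroxyl through a chair six-membered transition state to give the 1,3-anti diol (sets C6), and acid-catalysed lactonization under thermodynamic control should close the five-membered lactone on the allylic C6 oxygen, where the two ring substituents are trans, in preference to the cis-disubstituted lactone on O8.

Step 5
Reactants: 12 (4R,5R)-5-[(1E)-5-{[tert-butyl(dimethyl)silyl]oxy}-2-methylpent-1-en-1-yl]-4-{(S)-[(4R)-2,2-dimethyl-1,3-dioxolan-4-yl](hydroxy)methyl}oxolan-2-one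
Product: 13 (4S,5R)-5-[(1E)-5-{[tert-butyl(dimethyl)silyl]oxy}-2-methylpent-1-en-1-yl]-4-{(S)-[(4R)-2,2-dimethyl-1,3-dioxolan-4-yl][(triethylsilyl)oxy]methyl}oxolan-2-one
Conditions: Et3SiOTf, 2,6-lutidine, CH2Cl2, −78 → 0 °C
Reagents that add atoms: triethylsilyl trifluoromethanesulfonate CC[Si](CC)(CC)OS(=O)(=O)C(F)(F)F
Why: Standard silylation masks the C8 hydroxyl for the enolate chemistry of the next step and touches no stereocentre.

Step 6
Reactants: 13 (4S,5R)-5-[(1E)-5-{[tert-butyl(dimethyl)silyl]oxy}-2-methylpent-1-en-1-yl]-4-{(S)-[(4R)-2,2-dimethyl-1,3-dioxolan-4-yl][(triethylsilyl)oxy]methyl}oxolan-2-one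
Product: 16 (4S,5R)-5-[(1E)-5-{[tert-butyl(dimethyl)silyl]oxy}-2-methylpent-1-en-1-yl]-4-{(S)-[(4R)-2,2-dimethyl-1,3-dioxolan-4-yl][(triethylsilyl)oxy]methyl}-3-methylideneoxolan-2-one, via Mannich base 14 (not isolated), via ammonium iodide 15 (not isolated)
Conditions: LiN(iPr)2, THF, −78 °C; Eschenmoser's salt, −78 → 0 °C; then MeI, MeOH, rt; then aqueous NaHCO3, CH2Cl2, rt
Reagents that add atoms: N,N-dimethylmethyleneiminium iodide (Eschenmoser's salt) C=[N+](C)C.[I-]
Why: The lactone lithium enolate is aminomethylated (Mannich reaction, trans to the C7 substituent) and quaternization followed by base-induced elimination of trimethylamine should give the exocyclic C11=C13 methylene, which removes the transient C11 stereocentre.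

Step 7
Reactants: 16 (4S,5R)-5-[(1E)-5-{[tert-butyl(dimethyl)silyl]oxy}-2-methylpent-1-en-1-yl]-4-{(S)-[(4R)-2,2-dimethyl-1,3-dioxolan-4-yl][(triethylsilyl)oxy]methyl}-3-methylideneoxolan-2-one
Product: 17 (4R,5R)-4-{(S)-[(4R)-2,2-dimethyl-1,3-dioxolan-4-yl](hydroxy)methyl}-5-[(1E)-5-hydroxy-2-methylpent-1-en-1-yl]-3-methylideneoxolan-2-one
Conditions: HF·pyridine, pyridine, THF, 0 °C → rt
Reagents that add atoms: none
Why: Buffered fluoride desilylation should cleave both silyl ethers while the acetonide, the lactone and the acrylate unit stay intact under these non-basic conditions.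

Step 8
Reactants: 17 (4R,5R)-4-{(S)-[(4R)-2,2-dimethyl-1,3-dioxolan-4-yl](hydroxy)methyl}-5-[(1E)-5-hydroxy-2-methylpent-1-en-1-yl]-3-methylideneoxolan-2-one
Product: 18 (4E)-5-[(2R,3R)-3-{(S)-[(4R)-2,2-dimethyl-1,3-dioxolan-4-yl](hydroxy)methyl}-4-methylidene-5-oxooxolan-2-yl]-4-methylpent-4-enal
Conditions: 2,2,6,6-tetramethylpiperidin-1-oxyl (cat.), PhI(OAc)2, CH2Cl2, rt
Reagents that add atoms: none
Why: The nitroxyl-catalysed oxidation is selective for primary over hindered secondary alcohols, so only the C1 hydroxyl should be taken to the aldehyde.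

Step 9
Reactants: 18 (4E)-5-[(2R,3R)-3-{(S)-[(4R)-2,2-dimethyl-1,3-dioxolan-4-yl](hydroxy)methyl}-4-methylidene-5-oxooxolan-2-yl]-4-methylpent-4-enal
Product: 19 methyl (2Z,6E)-7-[(2R,3R)-3-{(S)-[(4R)-2,2-dimethyl-1,3-dioxolan-4-yl](hydroxy)methyl}-4-methylidene-5-oxooxolan-2-yl]-2-iodo-6-methylhepta-2,6-dienoate
Conditions: Ph3P=CHCO2Me, N-iodosuccinimide, MeCN, −20 °C; then 18, −20 °C → rt
Reagents that add atoms: methyl (triphenylphosphoranylidene)acetate COC(=O)C=P(c1ccccc1)(c1ccccc1)c1ccccc1; N-iodosuccinimide O=C1CCC(=O)N1I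
Why: Wittig olefination with the stabilised α-iodo ylide generated in situ should give the (Z)-α-iodoenoate (iodine cis to the chain, ester trans to it) as the major isomer and tolerates the free C8 hydroxyl.

Step 10
Reactants: 19 methyl (2Z,6E)-7-[(2R,3R)-3-{(S)-[(4R)-2,2-dimethyl-1,3-dioxolan-4-yl](hydroxy)methyl}-4-methylidene-5-oxooxolan-2-yl]-2-iodo-6-methylhepta-2,6-dienoate
Product: 20 methyl (2Z,6E)-7-[(2R,3S)-3-{(S)-[(4R)-2,2-dimethyl-1,3-dioxolan-4-yl][(2-methylprop-2-enoyl)oxy]methyl}-4-methylidene-5-oxooxolan-2-yl]-2-iodo-6-methylhepta-2,6-dienoate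
Conditions: methacrylic anhydride, Et3N, 4-(dimethylamino)pyridine (cat.), CH2Cl2, 0 °C → rt
Reagents that add atoms: methacrylic anhydride C=C(C)C(=O)OC(=O)C(C)=C
Why: Nucleophile-catalysed acylation of the secondary C8 hydroxyl installs the methacrylate with retention at C8.

Step 11
Reactants: 20 methyl (2Z,6E)-7-[(2R,3S)-3-{(S)-[(4R)-2,2-dimethyl-1,3-dioxolan-4-yl][(2-methylprop-2-enoyl)oxy]methyl}-4-methylidene-5-oxooxolan-2-yl]-2-iodo-6-methylhepta-2,6-dienoate
Product: 21 methyl (2Z,6E)-2-iodo-6-methyl-7-[(2R,3S)-4-methylidene-3-{(1S)-1-[(2-methylprop-2-enoyl)oxy]-2-oxoethyl}-5-oxooxolan-2-yl]hepta-2,6-dienoate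
Conditions: H5IO6, EtOAc, rt
Reagents that add atoms: none
Why: Periodic acid hydrolyses the terminal acetonide and cleaves the liberated 1,2-diol in one pot (glycol cleavage), excising the auxiliary carbon as formaldehyde and unveiling the C9 aldehyde next to the intact C8 stereocentre under non-basic conditions.

Step 12
Reactants: 21 methyl (2Z,6E)-2-iodo-6-methyl-7-[(2R,3S)-4-methylidene-3-{(1S)-1-[(2-methylprop-2-enoyl)oxy]-2-oxoethyl}-5-oxooxolan-2-yl]hepta-2,6-dienoate
Product: 23 methyl (3aS,4S,5S,6E,10E,11aR)-5-hydroxy-10-methyl-3-methylidene-4-[(2-methylprop-2-enoyl)oxy]-2-oxo-2,3,3a,4,5,8,9,11a-octahydrocyclodeca[b]furan-6-carboxylate, via alkenylchromium dichloride 22 (not isolated)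
Conditions: CrCl2 (excess), NiCl2 (cat.), degassed DMSO, rt, slow addition of 21 to a final concentration of about 2 mM
Reagents that add atoms: none
Why: Zerovalent nickel, formed from NiCl2 and CrCl2, inserts into the activated C10–I bond, transmetalation gives the trivalent alkenylchromium 22, and this adds to the C9 aldehyde to give the alcohol after hydrolysis of the chromium alkoxide (intramolecular Nozaki–Hiyama–Kishi reaction; the closest known reaction type is the Ni/Cr macrocyclization of alkenyl iodides onto aldehydes to medium rings). The ten-membered carbocycle is closed in a 10-exo-trig mode by the C9–C10 bond. The C1=C10 geometry is controlled by retention at the configurationally stable alkenylchromium, so the Z-iodide becomes the enoate with C2 and C9 cis on the ring (E by the priority rules). The new stereocentre C9 is controlled by the ring-forming transition state: with the chain anchored on the rigid trans-lactone, closure should pass through the crown-like conformer in which the C8 ester and the bulky developing C9–O–Cr group are both pseudo-equatorial and H8/H9 are anti, which is the 9S (8,9-threo) alcohol. The step needs chemoselectivity for the aldehyde over three ester carbonyls and two acrylate units, which the alkenylchromium reagent secures, and cyclization over oligomerization, which high dilution together with the turn imposed by the Z-iodoenoate and the lactone secures.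

Step 13
Reactants: 23 methyl (3aS,4S,5S,6E,10E,11aR)-5-hydroxy-10-methyl-3-methylidene-4-[(2-methylprop-2-enoyl)oxy]-2-oxo-2,3,3a,4,5,8,9,11a-octahydrocyclodeca[b]furan-6-carboxylate
Product: 24 methyl (3aS,4S,5S,6E,10E,11aR)-5-(acetyloxy)-10-methyl-3-methylidene-4-[(2-methylprop-2-enoyl)oxy]-2-oxo-2,3,3a,4,5,8,9,11a-octahydrocyclodeca[b]furan-6-carboxylate
Conditions: Ac2O, pyridine, 4-(dimethylamino)pyridine (cat.), CH2Cl2, 0 °C
Reagents that add atoms: acetic anhydride CC(=O)OC(C)=O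
Why: Nucleophile-catalysed acetylation of the allylic C9 hydroxyl is fast enough to outrun acyl migration from O8 and affects no stereocentre.

Step 14
Reactants: 24 methyl (3aS,4S,5S,6E,10E,11aR)-5-(acetyloxy)-10-methyl-3-methylidene-4-[(2-methylprop-2-enoyl)oxy]-2-oxo-2,3,3a,4,5,8,9,11a-octahydrocyclodeca[b]furan-6-carboxylate
Product: 25 methyl (1S,2R,4R,7E,9S,10S,11R)-9-(acetyloxy)-4-methyl-12-methylidene-10-[(2-methylprop-2-enoyl)oxy]-13-oxo-3,14-dioxatricyclo[9.3.0.0(2,4)]tetradec-7-ene-8-carboxylate (the target)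
Conditions: mCPBA, NaHCO3, CH2Cl2, 0 °C
Reagents that add atoms: 3-chloroperoxybenzoic acid OOC(=O)c1cccc(Cl)c1
Why: Prilezhaev epoxidation is chemoselective for the only electron-rich alkene (trisubstituted C4=C5; the other three are conjugated to carbonyls), is stereospecific so the E alkene gives the trans-epoxide, and should occur on the outer face of the alkene, which stands perpendicular to the mean plane of the ten-membered ring, to give the 4R,5R epoxide.

**Compound list**

1 | tert-butyldimethyl(pent-4-yn-1-yloxy)silane | C#CCCCO[Si](C)(C)C(C)(C)C | starting material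
2 | [(1E)-5-{[tert-butyl(dimethyl)silyl]oxy}-2-methylpent-1-en-1-yl]dimethylalumane | C[Al](C)/C=C(\C)CCCO[Si](C)(C)C(C)(C)C | intermediate (not isolated)
3 | tert-butyl{[(4E)-5-iodo-4-methylpent-4-en-1-yl]oxy}dimethylsilane | I/C=C(\C)CCCO[Si](C)(C)C(C)(C)C | intermediate
4 | methyl 4-chloro-4-oxobutanoate | COC(=O)CCC(=O)Cl | starting material
5 | [(1E)-5-{[tert-butyl(dimethyl)silyl]oxy}-2-methylpent-1-en-1-yl]lithium | [Li]/C=C(\C)CCCO[Si](C)(C)C(C)(C)C | intermediate (not isolated)
6 | chloro[(1E)-5-{[tert-butyl(dimethyl)silyl]oxy}-2-methylpent-1-en-1-yl]zinc | Cl[Zn]/C=C(\C)CCCO[Si](C)(C)C(C)(C)C | intermediate (not isolated)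
7 | methyl (5E)-9-{[tert-butyl(dimethyl)silyl]oxy}-6-methyl-4-oxonon-5-enoate | COC(=O)CCC(=O)/C=C(\C)CCCO[Si](C)(C)C(C)(C)C | intermediate
8 | (4R)-2,2-dimethyl-1,3-dioxolane-4-carbaldehyde | O=C[C@H]1COC(C)(C)O1 | starting material
9 | methyl (3E,5E)-9-{[tert-butyl(dimethyl)silyl]oxy}-4-[(dicyclohexylboranyl)oxy]-6-methylnona-3,5-dienoate | COC(=O)C/C=C(/OB(C1CCCCC1)C1CCCCC1)\C=C(/C)CCCO[Si](C)(C)C(C)(C)C | intermediate (not isolated)
10 | methyl (3R,5E)-9-{[tert-butyl(dimethyl)silyl]oxy}-3-{(S)-[(4R)-2,2-dimethyl-1,3-dioxolan-4-yl](hydroxy)methyl}-6-methyl-4-oxonon-5-enoate | COC(=O)C[C@H]([C@H](O)[C@H]1COC(C)(C)O1)C(=O)/C=C(\C)CCCO[Si](C)(C)C(C)(C)C | intermediate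
11 | methyl (3S,4R,5E)-9-{[tert-butyl(dimethyl)silyl]oxy}-3-{(S)-[(4R)-2,2-dimethyl-1,3-dioxolan-4-yl](hydroxy)methyl}-4-hydroxy-6-methylnon-5-enoate | COC(=O)C[C@H]([C@H](O)[C@H]1COC(C)(C)O1)[C@H](O)/C=C(\C)CCCO[Si](C)(C)C(C)(C)C | intermediate (not isolated)
12 | (4R,5R)-5-[(1E)-5-{[tert-butyl(dimethyl)silyl]oxy}-2-methylpent-1-en-1-yl]-4-{(S)-[(4R)-2,2-dimethyl-1,3-dioxolan-4-yl](hydroxy)methyl}oxolan-2-one | O=C1C[C@H]([C@H](O)[C@H]2COC(C)(C)O2)[C@@H](/C=C(\C)CCCO[Si](C)(C)C(C)(C)C)O1 | intermediate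
13 | (4S,5R)-5-[(1E)-5-{[tert-butyl(dimethyl)silyl]oxy}-2-methylpent-1-en-1-yl]-4-{(S)-[(4R)-2,2-dimethyl-1,3-dioxolan-4-yl][(triethylsilyl)oxy]methyl}oxolan-2-one | O=C1C[C@H]([C@H](O[Si](CC)(CC)CC)[C@H]2COC(C)(C)O2)[C@@H](/C=C(\C)CCCO[Si](C)(C)C(C)(C)C)O1 | intermediate
14 | (3R,4S,5R)-3-[(dimethylamino)methyl] derivative of 13 (aminomethyl group trans to the C4 substituent) | O=C1[C@@H](CN(C)C)[C@H]([C@H](O[Si](CC)(CC)CC)[C@H]2COC(C)(C)O2)[C@@H](/C=C(\C)CCCO[Si](C)(C)C(C)(C)C)O1 | intermediate (not isolated)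
15 | N-methyl quaternary ammonium iodide of 14 | O=C1[C@@H](C[N+](C)(C)C)[C@H]([C@H](O[Si](CC)(CC)CC)[C@H]2COC(C)(C)O2)[C@@H](/C=C(\C)CCCO[Si](C)(C)C(C)(C)C)O1.[I-] | intermediate (not isolated)
16 | (4S,5R)-5-[(1E)-5-{[tert-butyl(dimethyl)silyl]oxy}-2-methylpent-1-en-1-yl]-4-{(S)-[(4R)-2,2-dimethyl-1,3-dioxolan-4-yl][(triethylsilyl)oxy]methyl}-3-methylideneoxolan-2-one | O=C1C(=C)[C@H]([C@H](O[Si](CC)(CC)CC)[C@H]2COC(C)(C)O2)[C@@H](/C=C(\C)CCCO[Si](C)(C)C(C)(C)C)O1 | intermediate
17 | (4R,5R)-4-{(S)-[(4R)-2,2-dimethyl-1,3-dioxolan-4-yl](hydroxy)methyl}-5-[(1E)-5-hydroxy-2-methylpent-1-en-1-yl]-3-methylideneoxolan-2-one | O=C1C(=C)[C@H]([C@H](O)[C@H]2COC(C)(C)O2)[C@@H](/C=C(\C)CCCO)O1 | intermediate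
18 | (4E)-5-[(2R,3R)-3-{(S)-[(4R)-2,2-dimethyl-1,3-dioxolan-4-yl](hydroxy)methyl}-4-methylidene-5-oxooxolan-2-yl]-4-methylpent-4-enal | O=C1C(=C)[C@H]([C@H](O)[C@H]2COC(C)(C)O2)[C@@H](/C=C(\C)CCC=O)O1 | intermediate
19 | methyl (2Z,6E)-7-[(2R,3R)-3-{(S)-[(4R)-2,2-dimethyl-1,3-dioxolan-4-yl](hydroxy)methyl}-4-methylidene-5-oxooxolan-2-yl]-2-iodo-6-methylhepta-2,6-dienoate | O=C1C(=C)[C@H]([C@H](O)[C@H]2COC(C)(C)O2)[C@@H](/C=C(\C)CC/C=C(\I)C(=O)OC)O1 | intermediate
20 | methyl (2Z,6E)-7-[(2R,3S)-3-{(S)-[(4R)-2,2-dimethyl-1,3-dioxolan-4-yl][(2-methylprop-2-enoyl)oxy]methyl}-4-methylidene-5-oxooxolan-2-yl]-2-iodo-6-methylhepta-2,6-dienoate | O=C1C(=C)[C@H]([C@H](OC(=O)C(C)=C)[C@H]2COC(C)(C)O2)[C@@H](/C=C(\C)CC/C=C(\I)C(=O)OC)O1 | intermediate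
21 | methyl (2Z,6E)-2-iodo-6-methyl-7-[(2R,3S)-4-methylidene-3-{(1S)-1-[(2-methylprop-2-enoyl)oxy]-2-oxoethyl}-5-oxooxolan-2-yl]hepta-2,6-dienoate | O=C1C(=C)[C@H]([C@H](OC(=O)C(C)=C)C=O)[C@@H](/C=C(\C)CC/C=C(\I)C(=O)OC)O1 | intermediate
22 | trivalent alkenylchromium dichloride of 21 (CrCl2 in place of iodine on C10, geometry retained) | O=C1C(=C)[C@H]([C@H](OC(=O)C(C)=C)C=O)[C@@H](/C=C(\C)CC/C=C(\[Cr](Cl)Cl)C(=O)OC)O1 | intermediate (not isolated)
23 | methyl (3aS,4S,5S,6E,10E,11aR)-5-hydroxy-10-methyl-3-methylidene-4-[(2-methylprop-2-enoyl)oxy]-2-oxo-2,3,3a,4,5,8,9,11a-octahydrocyclodeca[b]furan-6-carboxylate | C=C(C)C(=O)O[C@H]1[C@H]2C(=C)C(=O)O[C@@H]2/C=C(\C)CC/C=C(/C(=O)OC)[C@@H]1O | intermediate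
24 | methyl (3aS,4S,5S,6E,10E,11aR)-5-(acetyloxy)-10-methyl-3-methylidene-4-[(2-methylprop-2-enoyl)oxy]-2-oxo-2,3,3a,4,5,8,9,11a-octahydrocyclodeca[b]furan-6-carboxylate | C=C(C)C(=O)O[C@H]1[C@H]2C(=C)C(=O)O[C@@H]2/C=C(\C)CC/C=C(/C(=O)OC)[C@@H]1OC(C)=O | intermediate
25 | methyl (1S,2R,4R,7E,9S,10S,11R)-9-(acetyloxy)-4-methyl-12-methylidene-10-[(2-methylprop-2-enoyl)oxy]-13-oxo-3,14-dioxatricyclo[9.3.0.0(2,4)]tetradec-7-ene-8-carboxylate | C=C(C)C(=O)O[C@H]1[C@H]2C(=C)C(=O)O[C@@H]2[C@H]2O[C@]2(C)CC/C=C(/C(=O)OC)[C@@H]1OC(C)=O | target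

**Step count.** Total: 14 steps. Longest linear sequence: 14 steps (1 → 25; fragments 4 and 8 enter as commercial materials).

**Steps most likely to fail**

Step 12 (key step). The aldehyde may be attacked on its other face: the open-chain polar Felkin–Anh preference of an α-acyloxy aldehyde opposes the 8,9-threo arrangement that the ring conformer is expected to impose, so the C9 epimer could form mainly.

Step 14. The peracid may attack the other face of the C4=C5 alkene if the ring populates a conformer that exposes it, giving the diastereomeric epoxide. Fallback, setting out from 24: NBS in aqueous 1,2-dimethoxyethane at 0 °C should form the bromonium ion on the same exposed face and be opened by water at the tertiary C4 from the opposite side, giving the bromohydrin methyl (3aR,4S,5S,6E,10R,11S,11aS)-5-(acetyloxy)-11-bromo-10-hydroxy-10-methyl-3-methylidene-4-[(2-methylprop-2-enoyl)oxy]-2-oxo-2,3,3a,4,5,8,9,10,11,11a-decahydrocyclodeca[b]furan-6-carboxylate F1. K2CO3 in MeCN then closes the epoxide by displacement of bromide at C5 with inversion, which places the oxygen on the face that direct epoxidation does not reach, and the sequence returns at 25.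

Step 4. Lactonization may proceed through the C8 hydroxyl or stop at a lactone mixture, and the 1,3-anti induction may be incomplete. Fallback, setting out from 10: the C8 hydroxyl is silylated first (Et3SiOTf, 2,6-lutidine) to give methyl (3R,5E)-9-{[tert-butyl(dimethyl)silyl]oxy}-3-{(S)-[(4R)-2,2-dimethyl-1,3-dioxolan-4-yl][(triethylsilyl)oxy]methyl}-6-methyl-4-oxonon-5-enoate F2. The enone carbonyl is then reduced under reagent control with catecholborane and (3aR)-1-methyl-3,3-diphenyltetrahydro-1H,3H-pyrrolo[1,2-c][1,3,2]oxazaborole (Corey–Bakshi–Shibata reduction, the alkenyl group acting as the larger substituent) to methyl (3S,4R,5E)-9-{[tert-butyl(dimethyl)silyl]oxy}-3-{(S)-[(4R)-2,2-dimethyl-1,3-dioxolan-4-yl][(triethylsilyl)oxy]methyl}-4-hydroxy-6-methylnon-5-enoate F3. Its only free hydroxyl lactonizes (pyridinium p-toluenesulfonate, toluene, 40 °C) to 13, which bypasses the hydroxyl-directed reduction, the ambiguous lactonization and the separate silylation.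

**Further compounds**

F1 | step 14 | methyl (3aR,4S,5S,6E,10R,11S,11aS)-5-(acetyloxy)-11-bromo-10-hydroxy-10-methyl-3-methylidene-4-[(2-methylprop-2-enoyl)oxy]-2-oxo-2,3,3a,4,5,8,9,10,11,11a-decahydrocyclodeca[b]furan-6-carboxylate | C=C(C)C(=O)O[C@H]1[C@H]2C(=C)C(=O)O[C@@H]2[C@H](Br)[C@@](O)(C)CC/C=C(/C(=O)OC)[C@@H]1OC(C)=O
F2 | step 4 | methyl (3R,5E)-9-{[tert-butyl(dimethyl)silyl]oxy}-3-{(S)-[(4R)-2,2-dimethyl-1,3-dioxolan-4-yl][(triethylsilyl)oxy]methyl}-6-methyl-4-oxonon-5-enoate | COC(=O)C[C@H]([C@H](O[Si](CC)(CC)CC)[C@H]1COC(C)(C)O1)C(=O)/C=C(\C)CCCO[Si](C)(C)C(C)(C)C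
F3 | step 4 | methyl (3S,4R,5E)-9-{[tert-butyl(dimethyl)silyl]oxy}-3-{(S)-[(4R)-2,2-dimethyl-1,3-dioxolan-4-yl][(triethylsilyl)oxy]methyl}-4-hydroxy-6-methylnon-5-enoate | COC(=O)C[C@H]([C@H](O[Si](CC)(CC)CC)[C@H]1COC(C)(C)O1)[C@H](O)/C=C(\C)CCCO[Si](C)(C)C(C)(C)C
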